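**Plan**

- Numbering of the target: oxolane O1, C2 (aryl), C3 (CH2OH), C4 (aroyl), C5. The CH2OH carbon, C3, C4 and C5 are read as the carbonyl, α-, β- and γ-carbons of a γ-butyrolactone. At C3 the ring bond and the exocyclic bond change places when the ring oxygen moves to the C2 side, so a trans-α,β-disubstituted lactone becomes the 3,4-cis oxolane.
- Retrosynthesis cuts O1–C2 (benzylic ether), then C2–C3 (aldol) and the bond from C4 to the ketone carbon (acyl-anion conjugate addition), and adds one carbon back at C5 to reach a butenolide from D-glutamic acid.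
- Forward: butenolide 10, lithiated aryl dithiane 16 and O-benzylsyringaldehyde 13 are joined in one flask (step 8, no ring closed). Lactone reduction, desilylation and glycol cleavage/reduction give an acyclic triol. The oxolane, the only ring formed, closes last under acid (step 12), followed by dithiane hydrolysis and hydrogenolysis.
- Stereochemistry: the glutamate α-carbon (γ-carbon of 10) sets C4 by anti conjugate addition and C3 by trans aldol trapping, and is then cut down to the CH2 of C5. C2 is set in the cationic ring closure, trans to the C3 substituent.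

Key step: step 8

Remark: Ar = 4-benzyloxy-3,5-dimethoxyphenyl. Epimer mixtures at centres that are erased later (selenide carbon of 8, carbinol carbon of 18–22) are assumed to be carried forward unseparated.

**Route**

Step 1
Reactants: 1 D-glutamic acid
Product: 4 (R)-5-oxooxolane-2-carboxylic acid, via α-diazonium carboxylate 2 (not isolated), via (S)-α-lactone 3 (not isolated)
Conditions: NaNO2, aq HCl, 0 °C to rt
Reagents that add atoms: none
Why: Diazotisation of the α-amino acid, in which the α-carboxylate of 2 displaces N2 with inversion and the γ-carboxyl opens α-lactone 3 with a second inversion, should give the lactone acid with net retention (R).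

Step 2
Reactants: 4 (R)-5-oxooxolane-2-carboxylic acid
Product: 5 (R)-5-(hydroxymethyl)oxolan-2-one
Conditions: BH3·SMe2, THF, 0 °C to rt; MeOH quench
Reagents that add atoms: none
Why: Chemoselective borane reduction, since BH3 reduces a free carboxylic acid much faster than a lactone and does not touch the stereocentre.

Step 3
Reactants: 5 (R)-5-(hydroxymethyl)oxolan-2-one
Product: 6 (R)-5-[(tert-butyldiphenylsilyloxy)methyl]oxolan-2-one
Conditions: TBDPSCl, imidazole, DMF, 0 °C to rt
Reagents that add atoms: tert-butyl(chloro)diphenylsilane, CC(C)(C)[Si](Cl)(c1ccccc1)c1ccccc1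
Why: Imidazole-promoted silylation of the primary alcohol installs a bulky, base-stable group that later shields one face of the butenolide.

Step 4
Reactants: 6 (R)-5-[(tert-butyldiphenylsilyloxy)methyl]oxolan-2-one
Product: 8 (5R)-5-[(tert-butyldiphenylsilyloxy)methyl]-3-(phenylselanyl)oxolan-2-one (both C3 epimers), via lithium enolate 7 (not isolated)
Conditions: LiN(i-Pr)2, THF, −78 °C; then PhSeBr, −78 °C
Reagents that add atoms: phenylselanyl bromide, Br[Se]c1ccccc1
Why: α-Selenenylation of the kinetic lactone enolate 7, whose new C3 centre need not be controlled because it is removed in the next step.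

Step 5
Reactants: 8 (5R)-5-[(tert-butyldiphenylsilyloxy)methyl]-3-(phenylselanyl)oxolan-2-one
Product: 10 (R)-5-[(tert-butyldiphenylsilyloxy)methyl]furan-2(5H)-one, via selenoxide 9 (not isolated)
Conditions: 30% aq H2O2, pyridine, CH2Cl2, 0 °C to rt
Reagents that add atoms: none
Why: Selenoxide syn-elimination, in which either C3 epimer finds a syn hydrogen at C4, should give the conjugated butenolide under conditions that leave the γ-stereocentre intact.

Step 6
Reactants: 11 syringaldehyde; 12 benzyl bromide
Product: 13 4-benzyloxy-3,5-dimethoxybenzaldehyde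
Conditions: K2CO3, DMF, rt
Reagents that add atoms: none
Why: Williamson ether synthesis on the acidic, aldehyde-activated phenol.

Step 7
Reactants: 13 4-benzyloxy-3,5-dimethoxybenzaldehyde; 14 propane-1,3-dithiol
Product: 15 2-(4-benzyloxy-3,5-dimethoxyphenyl)-1,3-dithiane
Conditions: BF3·OEt2 (cat.), CH2Cl2, 0 °C to rt
Reagents that add atoms: none
Why: Lewis acid-catalysed dithioacetalisation of the aromatic aldehyde is fast at low temperature, so the aryl benzyl ether should survive the brief exposure to catalytic BF3.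

Step 8
Reactants: 15 2-(4-benzyloxy-3,5-dimethoxyphenyl)-1,3-dithiane; 10 (R)-5-[(tert-butyldiphenylsilyloxy)methyl]furan-2(5H)-one; 13 4-benzyloxy-3,5-dimethoxybenzaldehyde
Product: 18 (3S,4R,5R)-3-[Ar(hydroxy)methyl]-4-(2-Ar-1,3-dithian-2-yl)-5-[(tert-butyldiphenylsilyloxy)methyl]oxolan-2-one (both carbinol epimers), via 2-lithio-1,3-dithiane 16 (not isolated), via lithium enolate 17 (not isolated)
Conditions: 15, n-BuLi, THF, −78 °C; then 10, −78 °C; then 13, −78 °C; AcOH quench at −78 °C
Reagents that add atoms: none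
Why: n-BuLi removes the doubly sulfur-stabilised benzylic proton of 15; the soft carbanion 16 adds 1,4 to butenolide 10 and forms the bond from the β-carbon (future C4) to the masked ketone carbon, and the lithium enolate 17 then adds to aldehyde 13 to form the bond between the α-carbon (future C3) and the carbinol carbon (future C2). The closest known reaction type is the tandem conjugate addition of 2-lithio-2-aryl-1,3-dithianes to γ-substituted butenolides with aldol trapping of the enolate, a standard construction of lignan skeletons. No ring is closed; two skeletal bonds and two controlled stereocentres arise in one flask. The β-centre is controlled by the γ-silyloxymethyl group of 10, which shields one face so that 16 enters anti to it (4R), and the α-centre is controlled by the new bulky dithianyl group, anti to which the aldehyde is attacked (3S), which should give the trans,trans-lactone. The step needs 1,4- over 1,2-addition, secured by the delocalised aryl dithiane anion and the unhindered β-position, and it needs the two anti relationships, both relayed from the single glutamate-derived centre; the carbinol centre is left uncontrolled because it is ionised in step 12.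

Step 9
Reactants: 18 trans,trans-lactone adduct
Product: 19 (2R,3R,4R)-2-[Ar(hydroxy)methyl]-3-(2-Ar-1,3-dithian-2-yl)-5-(tert-butyldiphenylsilyloxy)pentane-1,4-diol
Conditions: LiAlH4, THF, 0 °C; aq NaOH work-up
Reagents that add atoms: none
Why: LiAlH4 reduction of the lactone to the 1,4-diol turns the lactone carbonyl into the future CH2OH on C3, while the dithiane, the benzyl ethers and the silyl ether are inert at 0 °C and no stereocentre is touched.

Step 10
Reactants: 19 silyl ether triol
Product: 20 (2R,3R,4R)-4-[Ar(hydroxy)methyl]-3-(2-Ar-1,3-dithian-2-yl)pentane-1,2,5-triol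
Conditions: Bu4NF, THF, 0 °C to rt
Reagents that add atoms: none
Why: Fluoride-mediated desilylation uncovers the terminal 1,2-diol without affecting any other group.

Step 11
Reactants: 20 tetraol
Product: 22 (2R,3R)-2-[Ar(hydroxy)methyl]-3-(2-Ar-1,3-dithian-2-yl)butane-1,4-diol, via aldehyde 21 (not isolated)
Conditions: NaIO4, THF–pH 7 buffer, 0 °C; extraction; then NaBH4, MeOH, 0 °C
Reagents that add atoms: none
Why: Periodate glycol cleavage of the only vicinal diol is fast at 0 °C and should outrun oxidation of the hindered 2,2-disubstituted dithiane, and aldehyde 21 (held as its lactols) is reduced at once by NaBH4 so that the glutamate carbon is excised and C5 becomes CH2OH before C4 can epimerise.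

Step 12
Reactants: 22 triol
Product: 24 [(2S,3R,4R)-2-Ar-4-(2-Ar-1,3-dithian-2-yl)oxolan-3-yl]methanol, via benzylic cation 23 (not isolated)
Conditions: CSA (cat.), CH2Cl2, 0 °C
Reagents that add atoms: none
Why: Acid-catalysed SN1 cycloetherification, in which both carbinol epimers ionise to the same 4-alkoxybenzyl cation 23; the C5 hydroxyl captures it 5-exo (the C3 hydroxymethyl could only form an oxetane) with the aryl group trans to the C3 substituent, the arrangement favoured both kinetically and thermodynamically over the all-cis alternative.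

Step 13
Reactants: 24 oxolane dithiane
Product: 25 Ar [(2S,3R,4R)-2-Ar-3-(hydroxymethyl)oxolan-4-yl] ketone
Conditions: Hg(ClO4)2, CaCO3, THF–H2O, 0 °C
Reagents that add atoms: water, O
Why: Hydrolysis of the dithioacetal assisted by thiophilic divalent mercury, run cold and buffered with carbonate so that neither acid nor base is available to enolise the new ketone at C4 or to ionise the benzylic ether at C2.

Step 14
Reactants: 25 dibenzyl ketone
Product: 26 ciwujiatone
Conditions: H2 (1 atm), 10% Pd/C, EtOAc, rt
Reagents that add atoms: none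
Why: Catalytic hydrogenolysis of the two aryl benzyl ethers is much faster than cleavage of the benzylic C2–O1 bond or reduction of the electron-rich aryl ketone, and the neutral medium leaves the 3,4-cis ketone unepimerised.

**Compound list**

1 | D-glutamic acid | N[C@H](CCC(=O)O)C(=O)O | starting material
2 | (R)-α-diazonium carboxylate of glutamic acid | N#[N+][C@H](CCC(=O)O)C(=O)[O-] | intermediate
3 | 3-[(2S)-3-oxooxiran-2-yl]propanoic acid (α-lactone) | O=C1O[C@H]1CCC(=O)O | intermediate
4 | (R)-5-oxooxolane-2-carboxylic acid | O=C1CC[C@H](C(=O)O)O1 | intermediate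
5 | (R)-5-(hydroxymethyl)oxolan-2-one | O=C1CC[C@H](CO)O1 | intermediate
6 | (R)-5-[(tert-butyldiphenylsilyloxy)methyl]oxolan-2-one | O=C1CC[C@H](CO[Si](c2ccccc2)(c2ccccc2)C(C)(C)C)O1 | intermediate
7 | lithium enolate of 6 | [Li]OC1=CC[C@H](CO[Si](c2ccccc2)(c2ccccc2)C(C)(C)C)O1 | intermediate
8 | (5R)-5-[(tert-butyldiphenylsilyloxy)methyl]-3-(phenylselanyl)oxolan-2-one, C3 epimers | O=C1C([Se]c2ccccc2)C[C@H](CO[Si](c2ccccc2)(c2ccccc2)C(C)(C)C)O1 | intermediate
9 | selenoxide of 8 | O=C1C([Se](=O)c2ccccc2)C[C@H](CO[Si](c2ccccc2)(c2ccccc2)C(C)(C)C)O1 | intermediate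
10 | (R)-5-[(tert-butyldiphenylsilyloxy)methyl]furan-2(5H)-one | O=C1C=C[C@H](CO[Si](c2ccccc2)(c2ccccc2)C(C)(C)C)O1 | intermediate
11 | syringaldehyde (4-hydroxy-3,5-dimethoxybenzaldehyde) | COc1cc(C=O)cc(OC)c1O | starting material
12 | benzyl bromide | BrCc1ccccc1 | starting material
13 | 4-benzyloxy-3,5-dimethoxybenzaldehyde | COc1cc(C=O)cc(OC)c1OCc1ccccc1 | intermediate
14 | propane-1,3-dithiol | SCCCS | starting material
15 | 2-(4-benzyloxy-3,5-dimethoxyphenyl)-1,3-dithiane | COc1cc(C2SCCCS2)cc(OC)c1OCc1ccccc1 | intermediate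
16 | 2-lithio-2-(4-benzyloxy-3,5-dimethoxyphenyl)-1,3-dithiane | [Li]C1(SCCCS1)c1cc(OC)c(OCc2ccccc2)c(OC)c1 | intermediate
17 | lithium (4R,5R)-4-(2-Ar-1,3-dithian-2-yl)-5-[(tert-butyldiphenylsilyloxy)methyl]-4,5-dihydrofuran-2-olate | [Li]OC1=C[C@@H](C2(SCCCS2)c2cc(OC)c(OCc3ccccc3)c(OC)c2)[C@H](CO[Si](c2ccccc2)(c2ccccc2)C(C)(C)C)O1 | intermediate
18 | (3S,4R,5R)-3-[Ar(hydroxy)methyl]-4-(2-Ar-1,3-dithian-2-yl)-5-[(tert-butyldiphenylsilyloxy)methyl]oxolan-2-one, both carbinol epimers | COc1cc(C2(SCCCS2)[C@H]2[C@H](CO[Si](c3ccccc3)(c3ccccc3)C(C)(C)C)OC(=O)[C@@H]2C(O)c2cc(OC)c(OCc3ccccc3)c(OC)c2)cc(OC)c1OCc1ccccc1 | intermediate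
19 | (2R,3R,4R)-2-[Ar(hydroxy)methyl]-3-(2-Ar-1,3-dithian-2-yl)-5-(tert-butyldiphenylsilyloxy)pentane-1,4-diol, carbinol epimers | OC[C@@H]([C@H]([C@@H](O)CO[Si](c1ccccc1)(c1ccccc1)C(C)(C)C)C1(SCCCS1)c1cc(OC)c(OCc2ccccc2)c(OC)c1)C(O)c1cc(OC)c(OCc2ccccc2)c(OC)c1 | intermediate
20 | (2R,3R,4R)-4-[Ar(hydroxy)methyl]-3-(2-Ar-1,3-dithian-2-yl)pentane-1,2,5-triol, carbinol epimers | OC[C@@H]([C@H]([C@@H](O)CO)C1(SCCCS1)c1cc(OC)c(OCc2ccccc2)c(OC)c1)C(O)c1cc(OC)c(OCc2ccccc2)c(OC)c1 | intermediate
21 | (2R,3R)-2-(2-Ar-1,3-dithian-2-yl)-3-[Ar(hydroxy)methyl]-4-hydroxybutanal, open form of its lactols | O=C[C@@H]([C@H](CO)C(O)c1cc(OC)c(OCc2ccccc2)c(OC)c1)C1(SCCCS1)c1cc(OC)c(OCc2ccccc2)c(OC)c1 | intermediate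
22 | (2R,3R)-2-[Ar(hydroxy)methyl]-3-(2-Ar-1,3-dithian-2-yl)butane-1,4-diol, carbinol epimers | OC[C@@H]([C@H](CO)C1(SCCCS1)c1cc(OC)c(OCc2ccccc2)c(OC)c1)C(O)c1cc(OC)c(OCc2ccccc2)c(OC)c1 | intermediate
23 | benzylic cation formed from 22 by loss of the carbinol hydroxyl | OC[C@@H]([C@H](CO)C1(SCCCS1)c1cc(OC)c(OCc2ccccc2)c(OC)c1)[CH+]c1cc(OC)c(OCc2ccccc2)c(OC)c1 | intermediate
24 | [(2S,3R,4R)-2-Ar-4-(2-Ar-1,3-dithian-2-yl)oxolan-3-yl]methanol | COc1cc(C2(SCCCS2)[C@H]2CO[C@H](c3cc(OC)c(OCc4ccccc4)c(OC)c3)[C@H]2CO)cc(OC)c1OCc1ccccc1 | intermediate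
25 | (4-benzyloxy-3,5-dimethoxyphenyl)[(3R,4R,5S)-5-(4-benzyloxy-3,5-dimethoxyphenyl)-4-(hydroxymethyl)oxolan-3-yl]methanone | COc1cc(C(=O)[C@H]2CO[C@H](c3cc(OC)c(OCc4ccccc4)c(OC)c3)[C@H]2CO)cc(OC)c1OCc1ccccc1 | intermediate
26 | ciwujiatone, (4-hydroxy-3,5-dimethoxyphenyl)[(3R,4R,5S)-5-(4-hydroxy-3,5-dimethoxyphenyl)-4-(hydroxymethyl)oxolan-3-yl]methanone | COc1cc(C(=O)[C@H]2CO[C@H](c3cc(OC)c(O)c(OC)c3)[C@H]2CO)cc(OC)c1O | target

**Step count and risks**

Total step count: 14. Longest linear sequence: 12 steps (steps 1–5 and 8–14, from D-glutamic acid); the arene branch (steps 6 and 7) joins at step 8.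

Steps most likely to fail:

Step 11. What may go wrong: periodate oxidises a dithiane sulfur to the sulfoxide at a rate comparable with glycol cleavage, or the α-branched aldehyde epimerises at C4 before it is reduced. Fallback: the excision is avoided by placing the future C5 at the aldehyde oxidation level in the butenolide. Setting out from dithiane 15 and aldehyde 13, lithiated 16 is added in THF at −78 °C to (5R)-5-[(1R,2S,5R)-menthyloxy]furan-2(5H)-one F1 (available from 5-hydroxyfuran-2(5H)-one and (−)-menthol by acetalisation and crystallisation), anti to the menthyloxy group. The resulting lithium enolate F2 is trapped with 13 to give the trans,trans-lactone acetal F3. LiAlH4 in THF at 0 °C then reduces the lactone carbonyl, releases menthol from the opened hemiacetal and reduces aldehyde 21 as it forms, so that the route is rejoined at triol 22 without silyl cleavage or periodate.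

Step 12. What may go wrong: cation 23 is intercepted by the electron-rich arene on the dithiane carbon (Friedel–Crafts closure of a six-membered carbocycle) or by a dithiane sulfur, or product 24 re-ionises on longer exposure and drains into those products, with erosion of the C2 configuration. Fallback: unmasking and ring closure change places. Setting out from triol 22, Hg(ClO4)2 and CaCO3 in THF–H2O at 0 °C should give (2R,3R)-1-Ar-3-[Ar(hydroxy)methyl]-4-hydroxy-2-(hydroxymethyl)butan-1-one F4, in which the aroyl group deactivates its arene and no sulfur remains. CSA (cat.) in CH2Cl2 at 0 °C then ionises the carbinol to benzylic cation F5, which the C5 hydroxyl closes to ketone 25, where the route is rejoined.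

Step 8. What may go wrong: proton transfer from the γ-position of 10 to carbanion 16, Michael addition of enolate 17 to unreacted 10, or reversal of the aldol on warming, each of which lowers conversion to 18. Fallback: the one-flask three-component coupling is given up for two separate two-component reactions. Setting out from 15 and 10, the conjugate addition of 16 is quenched with NH4Cl to give (4R,5R)-4-(2-Ar-1,3-dithian-2-yl)-5-[(tert-butyldiphenylsilyloxy)methyl]oxolan-2-one F6, which is purified. LiN(i-Pr)2 in THF at −78 °C then regenerates enolate 17 in the absence of 10 and 16, and addition of 13 with an AcOH quench at −78 °C returns to adduct 18.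

Further compounds
F1 | step 11 | (5R)-5-[(1R,2S,5R)-menthyloxy]furan-2(5H)-one | CC(C)[C@@H]1CC[C@@H](C)C[C@H]1O[C@H]1C=CC(=O)O1
F2 | step 11 | lithium (4R,5R)-4-(2-Ar-1,3-dithian-2-yl)-5-[(1R,2S,5R)-menthyloxy]-4,5-dihydrofuran-2-olate | [Li]OC1=C[C@@H](C2(SCCCS2)c2cc(OC)c(OCc3ccccc3)c(OC)c2)[C@H](O[C@@H]2C[C@H](C)CC[C@H]2C(C)C)O1
F3 | step 11 | (3S,4R,5R)-3-[Ar(hydroxy)methyl]-4-(2-Ar-1,3-dithian-2-yl)-5-[(1R,2S,5R)-menthyloxy]oxolan-2-one, both carbinol epimers | COc1cc(C2(SCCCS2)[C@H]2[C@H](O[C@@H]3C[C@H](C)CC[C@H]3C(C)C)OC(=O)[C@@H]2C(O)c2cc(OC)c(OCc3ccccc3)c(OC)c2)cc(OC)c1OCc1ccccc1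
F4 | step 12 | (2R,3R)-1-Ar-3-[Ar(hydroxy)methyl]-4-hydroxy-2-(hydroxymethyl)butan-1-one, carbinol epimers | OC[C@@H]([C@H](CO)C(=O)c1cc(OC)c(OCc2ccccc2)c(OC)c1)C(O)c1cc(OC)c(OCc2ccccc2)c(OC)c1
F5 | step 12 | benzylic cation formed from F4 by loss of the carbinol hydroxyl | OC[C@@H]([C@H](CO)C(=O)c1cc(OC)c(OCc2ccccc2)c(OC)c1)[CH+]c1cc(OC)c(OCc2ccccc2)c(OC)c1
F6 | step 8 | (4R,5R)-4-(2-Ar-1,3-dithian-2-yl)-5-[(tert-butyldiphenylsilyloxy)methyl]oxolan-2-one | O=C1C[C@@H](C2(SCCCS2)c2cc(OC)c(OCc3ccccc3)c(OC)c2)[C@H](CO[Si](c2ccccc2)(c2ccccc2)C(C)(C)C)O1
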